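## Analysis of the target

Magnolignan H (22) is a 2,3-dihydro-1-benzofuran (O1, C2, C3, benzo ring A = C3a to C7a). Ring A is substituted everywhere except C5: an allyl group at C4, a 4-allylphenoxy group (ring D) on the C6 oxygen and a free hydroxyl at C7. C3 carries ring B, a 4-hydroxyphenyl unit joined ortho to its hydroxyl to ring C (2-hydroxy-5-allylphenyl), and C2 carries the hydroxymethyl carbon C9. The two stereocentres are C2 (R) and C3 (S), with hydroxymethyl and aryl cis. This is the less stable arrangement, so C2 has to be set under kinetic control and should never sit next to a carbonyl at C9. The sensitive groups are the three allyl groups (attacked by boranes and oxidants, prone to migrate into conjugation), the electron-rich ring A phenol and the doubly benzylic C3–H. The main difficulties are the crowding between the C3 aryl group and the C4 allyl group and the need to combine a hydration-type construction of C9–OH with three terminal alkenes. The strategy rests on reading O1–C7a–C3a as a phenol oxygen with its ortho carbon (a 1,3-binucleophile) and C3–C2–C9 as a γ-aryl propargylic electrophile: joining them closes the furan ring, sets C3 and leaves C9 as an exocyclic methylene from which C2 can be set.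

## Retrosynthetic reasoning

**22 to 21.** The two phenolic hydroxyls of rings B and C are unmasked last from their methoxymethyl ethers. Mild acid in methanol touches neither the allyl groups nor the cis ring fusion, since C2 bears no carbonyl and the C2–O1 bond is not benzylic.

**21 to 20.** The allyl–aryl bonds on ring C and ring D are cut back to aryl chlorides. Allyl groups cannot be present when C9 is hydroborated, whereas chlorides survive every earlier step, including the Suzuki coupling of an aryl iodide, the Grignard addition and the copper catalysis. The forward step is a double cross-coupling with an allylboron reagent.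

**20 to 18 to 17.** The C4–allyl bond is cut by a para-Claisen rearrangement, leading back to the O7 allyl ether 18 and the phenol 17. C4 is para to O7, and both ortho positions of O7 (C6 and C7a) are blocked, so the allyl group can only end up at C4. It is delivered intramolecularly to the most crowded position of ring A, and C4 stays unsubstituted until after the ring-forming step.

**17 to 16.** O7 must be free only for the allylation, so it is carried as a 4-methoxybenzyl ether, orthogonal to the methoxymethyl ethers and cleavable by oxidation before any allyl group is present.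

**16 to 14.** The C9–O bond and the C2–H bond are traced to hydroboration–oxidation of the exocyclic enol ether 14. Boron goes to the terminal carbon C9 (β to oxygen and unhindered), and hydrogen goes to C2 from the face of the bicycle opposite ring B. This pushes C9 onto the face of ring B and gives the cis product.

**14 to 6 and 12.** This is the key disconnection: C3–C3a and O1–C2 are cut together. The phenol 6 supplies O1 and its ortho carbon; the racemic propargylic acetate 12 supplies C3, C2 and C9. One copper-catalysed operation has to form both bonds, close the five-membered ring and set C3 by catalyst control from a racemic electrophile. No other disconnection reaches the ring and a stereocentre from two fragments of this simplicity.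

**12 to 11 to 10 to 9 to 7 and 8.** The acetate comes from the propargylic alcohol 11, made by adding an ethynyl nucleophile to aldehyde 10 (bond C3–C2). Aldehyde 10 is the bis-methoxymethyl ether of biaryl 9, whose ring B–ring C bond comes from a Suzuki coupling of iodide 7 with boronic acid 8. The iodide reacts and the chloride is left for later.

**6 to 4 to 2 and 3, and 2 to 1.** The phenol hydroxyl of 6 is traced to an aldehyde (Baeyer–Villiger oxidation and formate cleavage of 4). The diaryl ether bond of 4 is cut to aryl bromide 2 and 4-chlorophenol 3 (Ullmann coupling, C–Br reacting in preference to C–Cl). Bromide 2 is the 4-methoxybenzyl ether of the commercial salicylaldehyde 1. Starting from 1 fixes the 1,2,3-trioxygenation pattern without any selective manipulation of a catechol.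

## Alternatives that were turned down

**Alternative 1:** Auxiliary-controlled conjugate addition with enolate hydroxylation. The disconnection cuts the bond from C3 to ring B and treats the C2–O1 bond as a C2 hydroxyl; O1–C7a would be closed later by intramolecular aryl ether formation. In the forward key step the aryl Grignard reagent A3, with CuBr·SMe2 (monovalent copper), adds to the ring A cinnamoyl imide A2, and the magnesium enolate is oxidised by an N-sulfonyloxaziridine to give the hydroxy imide A1.

- For it: both stereocentres come from one auxiliary with well-understood models. All three allyl groups are carried from the start, so there are no chloride placeholders, no hydroboration and no late cross-coupling. On these points it is stronger than the chosen route.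
- Against it: the β-aryl group of A2 is trioxygenated and carries an ortho bromine, so the acceptor is both electron-rich and hindered. The relative configuration depends on a second face selection at the enolate. No ring is closed: the C2 hydroxyl of A1 must still be coupled to a hindered aryl bromide under base and copper or palladium while C2 is α to a carbonyl, which is the situation in which the cis compound epimerises. Zerovalent palladium would also cleave the allyl aryl ether. The auxiliary is stoichiometric, and A2 needs a long fragment synthesis.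
- Comparison: the chosen route is catalytic, closes the ring in the stereo-determining step and never places a carbonyl next to C2. It pays for this with the placeholder chlorides.

**Alternative 2:** Iminium-catalysed Friedel–Crafts alkylation. The disconnection cuts C3–C3a and ties O1 temporarily to C9. In the forward key step phenol A5 adds through its ortho carbon to the β-carbon of enal A6, activated by a diarylprolinol silyl ether, and the phenol oxygen closes a six-membered lactol, giving A4.

- For it: it is metal-free and catalytic. The fragments carry all three allyl groups, and A5 is an obovatol-type phenol. In protecting-group and redox economy of the allyl groups it is stronger than the chosen route.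
- Against it: the reacting carbon of A5 lies between the hydroxyl and the allyl group on a ring of only moderate nucleophilicity. A6 is a donor-substituted cinnamaldehyde and forms a weakly electrophilic iminium ion. The step closes the wrong ring (O1 on C9, not on C2) and sets only C3. C2 must then be oxygenated in a separate stereoselective step, the aldehyde reduced and O1–C2 closed with inversion; the intermediate α-oxygenated aldehyde is epimerisable. At least five further operations are needed before the ring system exists.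
- Comparison: the chosen route forms the five-membered ring directly and sets C2 on a rigid bicycle by substrate control.

**Alternative 3:** Rhodium carbene C–H insertion. The disconnection cuts C2–C3. In the forward key step the diaryldiazomethane A8 loses dinitrogen at the chiral divalent rhodium dimer Rh2(PTAD)4, with its enantiomer chosen for the (2R,3S) product, and the carbene carbon inserts into a C–H bond of the O1–CH2 group, giving the cis-dihydrobenzofuran A7.

- For it: one step forms the ring and both stereocentres, and cis selectivity is inherent in insertions of diaryl carbenes into ether C–H bonds. The allyl groups are in place, and only Claisen rearrangement, desilylation and acetal cleavage would follow. In stereocentres per step and in length of the endgame it is stronger than the chosen route.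
- Against it: the C–H bond that must react carries a β-silyloxy group, which makes it less hydridic and the insertion slower. That gives room for azine formation and for reaction of the carbene with the four alkenes present. A8 must be made by oxidising the hydrazone of a hindered, ortho-oxygenated benzophenone, and that ketone requires a fully elaborated ring A organometallic, the longest fragment synthesis of all four plans.
- Comparison: the chosen route offers two short fragment syntheses, a cheap copper catalyst and an enantioconvergent key step on a racemic partner. It accepts a separate, substrate-controlled step for C2 and three extra steps for the allyl groups.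

Key step: step 8

## Assumptions

- The ligand enantiomer written in step 8 is assumed to give the (3S) product; if a test reaction shows the opposite sense, its mirror image is used.
- 3-Bromo-2-hydroxybenzaldehyde (1) and (5-chloro-2-hydroxyphenyl)boronic acid (8) are taken as catalogue chemicals.

## Route

Step 1
Reactants: 1 3-bromo-2-hydroxybenzaldehyde
Product: 2 3-bromo-2-[(4-methoxybenzyl)oxy]benzaldehyde
Conditions: PMBCl, K2CO3, DMF, 60 °C
Reagents that add atoms: 4-methoxybenzyl chloride, COc1ccc(CCl)cc1
Why: Williamson etherification of the acidic salicylaldehyde hydroxyl; the aldehyde and the aryl bromide are inert to carbonate.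

Step 2
Reactants: 2 3-bromo-2-[(4-methoxybenzyl)oxy]benzaldehyde; 3 4-chlorophenol
Product: 4 3-(4-chlorophenoxy)-2-[(4-methoxybenzyl)oxy]benzaldehyde
Conditions: CuI (10 mol %), N,N-dimethylglycine hydrochloride (30 mol %), Cs2CO3, dioxane, 100 °C
Reagents that add atoms: none
Why: Ullmann diaryl ether coupling; monovalent copper with the amino acid ligand activates the C–Br bond of 2 and leaves the C–Cl bond of 3 alone, and the non-enolisable aldehyde tolerates the carbonate base.

Step 3
Reactants: 4 3-(4-chlorophenoxy)-2-[(4-methoxybenzyl)oxy]benzaldehyde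
Product: 6 3-(4-chlorophenoxy)-2-[(4-methoxybenzyl)oxy]phenol, via aryl formate 5 (not isolated)
Conditions: mCPBA, CH2Cl2, 0 °C to rt; then K2CO3 (cat.), MeOH, rt
Reagents that add atoms: 3-chloroperoxybenzoic acid, O=C(OO)c1cccc(Cl)c1
Why: Baeyer–Villiger oxidation of an ortho-alkoxybenzaldehyde, in which the electron-rich aryl group migrates in preference to hydride; methanolysis of formate 5 frees the phenol without touching the two ethers.

Step 4
Reactants: 7 4-hydroxy-3-iodobenzaldehyde; 8 (5-chloro-2-hydroxyphenyl)boronic acid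
Product: 9 5'-chloro-2',6-dihydroxybiphenyl-3-carbaldehyde
Conditions: Pd(dppf)Cl2 (3 mol %), K2CO3, dioxane/H2O, 80 °C
Reagents that add atoms: none
Why: Suzuki–Miyaura coupling; zerovalent palladium inserts into C–I far faster than into C–Cl, and aqueous carbonate allows both partners to be used as free phenols.

Step 5
Reactants: 9 5'-chloro-2',6-dihydroxybiphenyl-3-carbaldehyde
Product: 10 5'-chloro-2',6-bis(methoxymethoxy)biphenyl-3-carbaldehyde
Conditions: MOMCl, i-Pr2NEt, CH2Cl2, 0 °C to rt
Reagents that add atoms: chloromethyl methyl ether, COCCl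
Why: Double O-alkylation of the phenols to acetals that withstand Grignard reagents, amine bases, boranes, DDQ and palladium catalysis and fall to mild acid at the end.

Step 6
Reactants: 10 5'-chloro-2',6-bis(methoxymethoxy)biphenyl-3-carbaldehyde
Product: 11 rac-1-[5'-chloro-2',6-bis(methoxymethoxy)biphenyl-3-yl]prop-2-yn-1-ol
Conditions: HC≡CMgBr, THF, 0 °C
Reagents that add atoms: ethynylmagnesium bromide, C#C[Mg]Br
Why: 1,2-Addition of an alkynyl Grignard reagent to an aryl aldehyde forms the C3–C2 bond; the racemate is acceptable because the key step is enantioconvergent.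

Step 7
Reactants: 11 rac-1-[5'-chloro-2',6-bis(methoxymethoxy)biphenyl-3-yl]prop-2-yn-1-ol
Product: 12 rac-1-[5'-chloro-2',6-bis(methoxymethoxy)biphenyl-3-yl]prop-2-yn-1-yl acetate
Conditions: Ac2O, Et3N, DMAP (cat.), CH2Cl2, 0 °C
Reagents that add atoms: acetic anhydride, CC(=O)OC(C)=O
Why: DMAP-catalysed acylation of a secondary alcohol installs the leaving group for the copper step; the terminal alkyne stays free, as the catalysis requires.

Step 8
Reactants: 6 3-(4-chlorophenoxy)-2-[(4-methoxybenzyl)oxy]phenol; 12 rac-1-[5'-chloro-2',6-bis(methoxymethoxy)biphenyl-3-yl]prop-2-yn-1-yl acetate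
Product: 14 (3S)-3-[5'-chloro-2',6-bis(methoxymethoxy)biphenyl-3-yl]-6-(4-chlorophenoxy)-7-[(4-methoxybenzyl)oxy]-2-methylidene-2,3-dihydro-1-benzofuran, via ortho-propargylated phenol 13 (not isolated)
Conditions: Cu(OTf)2 (5 mol %), (R)-1-[2-(diphenylphosphanyl)phenyl]-N-[1-(pyridin-2-yl)ethylidene]ethanamine (5.5 mol %), i-Pr2NEt (1.2 equiv), 6 (1.3 equiv), MeOH, −20 to 0 °C
Reagents that add atoms: none
Why: Amine and copper convert the terminal alkyne of 12 into a copper acetylide, acetate leaves, and a copper allenylidene results (monovalent copper, formed from Cu(OTf)2 in the flask); both enantiomers of 12 give this one planar electrophile, so the step is enantioconvergent. The closest known reaction type is the copper-catalysed asymmetric propargylic Friedel–Crafts substitution of naphthols and oxygen-rich phenols that runs on to a cycloisomerisation and delivers 2-methylene-2,3-dihydrofurans, a formal (3+2) annulation. The carbon of 6 that is ortho to the hydroxyl and para to the aryloxy group (the future C3a) attacks the γ-carbon and forms C3–C3a; the tridentate P,N,N ligand blocks one face of the allenylidene, so the configuration of C3 is set by the catalyst alone. Rearomatisation gives the copper acetylide of 13, whose phenol oxygen adds to the internal alkyne carbon in a 5-exo-dig closure (O1–C2), and protonation leaves the exocyclic methylene C9. The step needs carbon attack ortho to the hydroxyl: that carbon has the ortho-hydroxy, para-alkoxy pattern of the phenols known to react, the carbon para to the hydroxyl is crowded by the neighbouring aryloxy group, and only the ortho adduct can cyclise and so be drained off irreversibly. Attack through oxygen should not be a dead end, because the aryl propargyl ether so formed keeps the alkyne and an aryloxide leaving group and can return to the allenylidene. The MOM and PMB ethers and both aryl chlorides are inert to monovalent copper and amine; 14 is worked up without acid and carried on at once, since acid or base would move the double bond into the ring and destroy C3.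

Step 9
Reactants: 14 (3S)-3-[5'-chloro-2',6-bis(methoxymethoxy)biphenyl-3-yl]-6-(4-chlorophenoxy)-7-[(4-methoxybenzyl)oxy]-2-methylidene-2,3-dihydro-1-benzofuran
Product: 16 [(2R,3S)-3-[5'-chloro-2',6-bis(methoxymethoxy)biphenyl-3-yl]-6-(4-chlorophenoxy)-7-[(4-methoxybenzyl)oxy]-2,3-dihydro-1-benzofuran-2-yl]methanol, via C9 alkylborane 15 (not isolated)
Conditions: 9-BBN, THF, 0 °C to rt; then NaOH, H2O2, H2O, 0 °C
Reagents that add atoms: 9-borabicyclo[3.3.1]nonane, B1C2CCCC1CCC2 (its boron and carbons stay in 15 only); hydrogen peroxide, OO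
Why: Hydroboration–oxidation of a 1,1-disubstituted enol ether puts boron on the terminal carbon C9, β to oxygen, and the bulky borane adds syn from the face opposite the C3 aryl group, so hydrogen enters C2 anti to ring B and C9 becomes cis to it (2R). Oxidation of the C–B bond proceeds with retention and does not involve C2.

Step 10
Reactants: 16 [(2R,3S)-3-[5'-chloro-2',6-bis(methoxymethoxy)biphenyl-3-yl]-6-(4-chlorophenoxy)-7-[(4-methoxybenzyl)oxy]-2,3-dihydro-1-benzofuran-2-yl]methanol
Product: 17 (2R,3S)-3-[5'-chloro-2',6-bis(methoxymethoxy)biphenyl-3-yl]-6-(4-chlorophenoxy)-2-(hydroxymethyl)-2,3-dihydro-1-benzofuran-7-ol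
Conditions: DDQ (1.2 equiv), CH2Cl2/pH 7 buffer, 0 °C
Reagents that add atoms: none
Why: Oxidative cleavage of a 4-methoxybenzyl ether by hydride abstraction from its benzylic carbon and hydrolysis of the oxocarbenium ion; the MOM acetals and aryl chlorides do not react, and low temperature with a small excess of oxidant should spare the liberated phenol and the C3–H bond.

Step 11
Reactants: 17 (2R,3S)-3-[5'-chloro-2',6-bis(methoxymethoxy)biphenyl-3-yl]-6-(4-chlorophenoxy)-2-(hydroxymethyl)-2,3-dihydro-1-benzofuran-7-ol
Product: 18 [(2R,3S)-3-[5'-chloro-2',6-bis(methoxymethoxy)biphenyl-3-yl]-6-(4-chlorophenoxy)-7-(prop-2-enyloxy)-2,3-dihydro-1-benzofuran-2-yl]methanol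
Conditions: allyl bromide, K2CO3, acetone, 50 °C
Reagents that add atoms: allyl bromide, C=CCBr
Why: Williamson etherification; carbonate deprotonates only the phenol, so the primary alcohol is not alkylated.

Step 12
Reactants: 18 [(2R,3S)-3-[5'-chloro-2',6-bis(methoxymethoxy)biphenyl-3-yl]-6-(4-chlorophenoxy)-7-(prop-2-enyloxy)-2,3-dihydro-1-benzofuran-2-yl]methanol
Product: 20 (2R,3S)-3-[5'-chloro-2',6-bis(methoxymethoxy)biphenyl-3-yl]-6-(4-chlorophenoxy)-2-(hydroxymethyl)-4-(prop-2-enyl)-2,3-dihydro-1-benzofuran-7-ol, via ortho-dienone 19 (not isolated)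
Conditions: N,N-diethylaniline, 190 °C, sealed tube, argon
Reagents that add atoms: none
Why: Aromatic para-Claisen rearrangement: with both ortho positions occupied, the first [3,3] shift gives dienone 19 (the shift to C7a gives an equivalent dienone), which cannot enolise and passes the allyl group on by a Cope [3,3] shift to C4, where tautomerisation restores the phenol. The rearrangement of allyl 2,6-dialkoxyphenyl ethers to 4-allyl-2,6-dialkoxyphenols is the model; the stereocentres take no part.

Step 13
Reactants: 20 (2R,3S)-3-[5'-chloro-2',6-bis(methoxymethoxy)biphenyl-3-yl]-6-(4-chlorophenoxy)-2-(hydroxymethyl)-4-(prop-2-enyl)-2,3-dihydro-1-benzofuran-7-ol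
Product: 21 (2R,3S)-3-[2',6-bis(methoxymethoxy)-5'-(prop-2-enyl)biphenyl-3-yl]-2-(hydroxymethyl)-4-(prop-2-enyl)-6-[4-(prop-2-enyl)phenoxy]-2,3-dihydro-1-benzofuran-7-ol
Conditions: allylB(pin) (3 equiv), Pd(OAc)2 (5 mol %), XPhos [2-(dicyclohexylphosphanyl)-2',4',6'-triisopropylbiphenyl] (10 mol %), K3PO4, THF/H2O, 65 °C
Reagents that add atoms: allylboronic acid pinacol ester, C=CCB1OC(C)(C)C(C)(C)O1
Why: Double Suzuki–Miyaura allylation of aryl chlorides; the bulky dialkylbiarylphosphine lets zerovalent palladium insert into the two electron-rich C–Cl bonds, and an unsubstituted allyl group raises no regiochemical question. The free phenol and alcohol are tolerated by the aqueous phosphate conditions.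

Step 14
Reactants: 21 (2R,3S)-3-[2',6-bis(methoxymethoxy)-5'-(prop-2-enyl)biphenyl-3-yl]-2-(hydroxymethyl)-4-(prop-2-enyl)-6-[4-(prop-2-enyl)phenoxy]-2,3-dihydro-1-benzofuran-7-ol
Product: 22 magnolignan H, (2R,3S)-3-[2',6-dihydroxy-5'-(prop-2-enyl)biphenyl-3-yl]-2-(hydroxymethyl)-4-(prop-2-enyl)-6-[4-(prop-2-enyl)phenoxy]-2,3-dihydro-1-benzofuran-7-ol
Conditions: HCl (3 M aq., cat.), MeOH, 45 °C
Reagents that add atoms: none
Why: Acid-catalysed transacetalisation of the two aryl MOM ethers to methanol; terminal allyl groups and the cis-dihydrobenzofuran are stable to dilute acid because neither C2 nor C3 can ionise or enolise.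

## Compound list

1 | 3-bromo-2-hydroxybenzaldehyde | O=Cc1cccc(Br)c1O | starting material
2 | 3-bromo-2-[(4-methoxybenzyl)oxy]benzaldehyde | COc1ccc(COc2c(Br)cccc2C=O)cc1 | intermediate
3 | 4-chlorophenol | Oc1ccc(Cl)cc1 | starting material
4 | 3-(4-chlorophenoxy)-2-[(4-methoxybenzyl)oxy]benzaldehyde | COc1ccc(COc2c(Oc3ccc(Cl)cc3)cccc2C=O)cc1 | intermediate
5 | 3-(4-chlorophenoxy)-2-[(4-methoxybenzyl)oxy]phenyl formate | COc1ccc(COc2c(Oc3ccc(Cl)cc3)cccc2OC=O)cc1 | intermediate
6 | 3-(4-chlorophenoxy)-2-[(4-methoxybenzyl)oxy]phenol | COc1ccc(COc2c(Oc3ccc(Cl)cc3)cccc2O)cc1 | intermediate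
7 | 4-hydroxy-3-iodobenzaldehyde | O=Cc1ccc(O)c(I)c1 | starting material
8 | (5-chloro-2-hydroxyphenyl)boronic acid | OB(O)c1cc(Cl)ccc1O | starting material
9 | 5'-chloro-2',6-dihydroxybiphenyl-3-carbaldehyde | O=Cc1ccc(O)c(-c2cc(Cl)ccc2O)c1 | intermediate
10 | 5'-chloro-2',6-bis(methoxymethoxy)biphenyl-3-carbaldehyde | O=Cc1ccc(OCOC)c(-c2cc(Cl)ccc2OCOC)c1 | intermediate
11 | rac-1-[5'-chloro-2',6-bis(methoxymethoxy)biphenyl-3-yl]prop-2-yn-1-ol | OC(C#C)c1ccc(OCOC)c(-c2cc(Cl)ccc2OCOC)c1 | intermediate
12 | rac-1-[5'-chloro-2',6-bis(methoxymethoxy)biphenyl-3-yl]prop-2-yn-1-yl acetate | CC(=O)OC(C#C)c1ccc(OCOC)c(-c2cc(Cl)ccc2OCOC)c1 | intermediate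
13 | 6-[(1S)-1-[5'-chloro-2',6-bis(methoxymethoxy)biphenyl-3-yl]prop-2-yn-1-yl]-3-(4-chlorophenoxy)-2-[(4-methoxybenzyl)oxy]phenol | C#C[C@H](c1ccc(Oc2ccc(Cl)cc2)c(OCc2ccc(OC)cc2)c1O)c1ccc(OCOC)c(-c2cc(Cl)ccc2OCOC)c1 | intermediate
14 | (3S)-3-[5'-chloro-2',6-bis(methoxymethoxy)biphenyl-3-yl]-6-(4-chlorophenoxy)-7-[(4-methoxybenzyl)oxy]-2-methylidene-2,3-dihydro-1-benzofuran | Clc1ccc(Oc2ccc3c(c2OCc2ccc(OC)cc2)OC(=C)[C@H]3c2ccc(OCOC)c(-c3cc(Cl)ccc3OCOC)c2)cc1 | intermediate
15 | 9-{[(2S,3S)-3-[5'-chloro-2',6-bis(methoxymethoxy)biphenyl-3-yl]-6-(4-chlorophenoxy)-7-[(4-methoxybenzyl)oxy]-2,3-dihydro-1-benzofuran-2-yl]methyl}-9-borabicyclo[3.3.1]nonane (same spatial arrangement as 16; the descriptor of C2 changes because boron ranks below carbon) | Clc1ccc(Oc2ccc3c(c2OCc2ccc(OC)cc2)O[C@@H](CB2C4CCCC2CCC4)[C@H]3c2ccc(OCOC)c(-c3cc(Cl)ccc3OCOC)c2)cc1 | intermediate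
16 | [(2R,3S)-3-[5'-chloro-2',6-bis(methoxymethoxy)biphenyl-3-yl]-6-(4-chlorophenoxy)-7-[(4-methoxybenzyl)oxy]-2,3-dihydro-1-benzofuran-2-yl]methanol | Clc1ccc(Oc2ccc3c(c2OCc2ccc(OC)cc2)O[C@@H](CO)[C@H]3c2ccc(OCOC)c(-c3cc(Cl)ccc3OCOC)c2)cc1 | intermediate
17 | (2R,3S)-3-[5'-chloro-2',6-bis(methoxymethoxy)biphenyl-3-yl]-6-(4-chlorophenoxy)-2-(hydroxymethyl)-2,3-dihydro-1-benzofuran-7-ol | Clc1ccc(Oc2ccc3c(c2O)O[C@@H](CO)[C@H]3c2ccc(OCOC)c(-c3cc(Cl)ccc3OCOC)c2)cc1 | intermediate
18 | [(2R,3S)-3-[5'-chloro-2',6-bis(methoxymethoxy)biphenyl-3-yl]-6-(4-chlorophenoxy)-7-(prop-2-enyloxy)-2,3-dihydro-1-benzofuran-2-yl]methanol | Clc1ccc(Oc2ccc3c(c2OCC=C)O[C@@H](CO)[C@H]3c2ccc(OCOC)c(-c3cc(Cl)ccc3OCOC)c2)cc1 | intermediate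
19 | (2R,3S)-3-[5'-chloro-2',6-bis(methoxymethoxy)biphenyl-3-yl]-6-(4-chlorophenoxy)-2-(hydroxymethyl)-6-(prop-2-enyl)-2,3-dihydro-1-benzofuran-7(6H)-one (both configurations at C6) | Clc1ccc(OC2(CC=C)C=CC3=C(C2=O)O[C@@H](CO)[C@H]3c2ccc(OCOC)c(-c3cc(Cl)ccc3OCOC)c2)cc1 | intermediate
20 | (2R,3S)-3-[5'-chloro-2',6-bis(methoxymethoxy)biphenyl-3-yl]-6-(4-chlorophenoxy)-2-(hydroxymethyl)-4-(prop-2-enyl)-2,3-dihydro-1-benzofuran-7-ol | Clc1ccc(Oc2cc(CC=C)c3c(c2O)O[C@@H](CO)[C@H]3c2ccc(OCOC)c(-c3cc(Cl)ccc3OCOC)c2)cc1 | intermediate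
21 | (2R,3S)-3-[2',6-bis(methoxymethoxy)-5'-(prop-2-enyl)biphenyl-3-yl]-2-(hydroxymethyl)-4-(prop-2-enyl)-6-[4-(prop-2-enyl)phenoxy]-2,3-dihydro-1-benzofuran-7-ol | C=CCc1ccc(Oc2cc(CC=C)c3c(c2O)O[C@@H](CO)[C@H]3c2ccc(OCOC)c(-c3cc(CC=C)ccc3OCOC)c2)cc1 | intermediate
22 | magnolignan H, (2R,3S)-3-[2',6-dihydroxy-5'-(prop-2-enyl)biphenyl-3-yl]-2-(hydroxymethyl)-4-(prop-2-enyl)-6-[4-(prop-2-enyl)phenoxy]-2,3-dihydro-1-benzofuran-7-ol | C=CCc1ccc(Oc2cc(CC=C)c3c(c2O)O[C@@H](CO)[C@H]3c2ccc(O)c(-c3cc(CC=C)ccc3O)c2)cc1 | target

## Step count and least certain steps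

Total: 14 steps. Longest linear sequence: 11 steps (7 to 22, steps 4 to 14); the ring A branch (steps 1 to 3) joins at step 8.

**Step 8 (key step).** The most likely failure is capture of the allenylidene by the phenol oxygen or by methanol instead of by carbon, because ring A of 6 is a weaker carbon nucleophile than a naphthol. Attack para to the hydroxyl and incomplete face discrimination by the ligand are the next risks. The fallback sets out from aldehyde 2 and acetate 12 and comes back at alcohol 16. It lets ring A enter as a symmetric resorcinol and forms the ring D ether afterwards: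
- Aldehyde 2 is oxidised as in step 3 (mCPBA; then K2CO3, MeOH) through 3-bromo-2-[(4-methoxybenzyl)oxy]phenyl formate F1 to 3-bromo-2-[(4-methoxybenzyl)oxy]phenol F2.
- Hydroxylation of the bromide (Pd2(dba)3, 2-(di-tert-butylphosphanyl)-2',4',6'-triisopropylbiphenyl, KOH, dioxane/H2O, 100 °C) gives 2-[(4-methoxybenzyl)oxy]benzene-1,3-diol F3. Its two reactive carbons are equivalent, and each is ortho to one hydroxyl and para to the other.
- F3, used in excess to prevent a second annulation, and 12 under the conditions of step 8 should give, through 4-[(1S)-1-[5'-chloro-2',6-bis(methoxymethoxy)biphenyl-3-yl]prop-2-yn-1-yl]-2-[(4-methoxybenzyl)oxy]benzene-1,3-diol F4, the annulated phenol (3S)-3-[5'-chloro-2',6-bis(methoxymethoxy)biphenyl-3-yl]-7-[(4-methoxybenzyl)oxy]-2-methylidene-2,3-dihydro-1-benzofuran-6-ol F5.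
- Hydroboration–oxidation as in step 9 passes through the C9 borane 9-{[(2S,3S)-3-[5'-chloro-2',6-bis(methoxymethoxy)biphenyl-3-yl]-6-hydroxy-7-[(4-methoxybenzyl)oxy]-2,3-dihydro-1-benzofuran-2-yl]methyl}-9-borabicyclo[3.3.1]nonane F6 (drawn with the phenol free) to (2R,3S)-3-[5'-chloro-2',6-bis(methoxymethoxy)biphenyl-3-yl]-2-(hydroxymethyl)-7-[(4-methoxybenzyl)oxy]-2,3-dihydro-1-benzofuran-6-ol F7.
- Chan–Lam coupling of the phenol of F7 with 4-chlorophenylboronic acid (Cu(OAc)2, pyridine, 4 Å molecular sieves, CH2Cl2, air, rt) leaves the primary alcohol alone and gives 16.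

**Step 9.** The exocyclic double bond may migrate into the ring before the borane has added, which aromatises the furan and erases C3, and the borane may not discriminate fully between the two faces. The first risk is met by hydroborating the crude, base-washed solution of 14. The fallback sets out from 14 and comes back at 16. Dimethyldioxirane (acetone, −40 °C) epoxidises the enol ether from the face opposite ring B and gives (2R,3S)-3-[5'-chloro-2',6-bis(methoxymethoxy)biphenyl-3-yl]-6-(4-chlorophenoxy)-7-[(4-methoxybenzyl)oxy]-3H-spiro[1-benzofuran-2,2'-oxirane] F8. i-Bu2AlH (CH2Cl2, −78 °C) then binds the epoxide oxygen, opens the acetal C2–O bond and delivers hydride to C2 on the face of the departing oxygen, as in the reductive opening of 1,2-anhydro sugars at the acetal carbon. C9, now a hydroxymethyl group, is again cis to ring B.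

**Step 10.** The quinone may go on to oxidise the liberated, very electron-rich phenol, or abstract hydride from the doubly benzylic C3–H and dehydrogenate the ring to the benzofuran. The fallback sets out from 16 and comes back at 17 with no new compound: reductive instead of oxidative cleavage of the benzylic C–O bond by hydrogenolysis (H2 1 atm, Pd/C, EtOAc, rt, with Bu4NCl added to hold back reduction of the aryl chlorides).

**Step 12.** The allyl group has to pass through a blocked ortho position and arrive next to the C3 aryl group; at 190 °C, loss of the allyl group back to 17 or decomposition of the dienone may compete. The fallback sets out from 17 and comes back at 21, leaving out steps 11 and 12. NBS (MeCN, 0 °C) brominates 17 para to the free hydroxyl, the only open activated position, giving (2R,3S)-4-bromo-3-[5'-chloro-2',6-bis(methoxymethoxy)biphenyl-3-yl]-6-(4-chlorophenoxy)-2-(hydroxymethyl)-2,3-dihydro-1-benzofuran-7-ol F9. The coupling of step 13, with one more equivalent of the allylboronate, then replaces the bromide and both chlorides.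

**Step 13.** Oxidative addition into two electron-rich aryl chlorides may be incomplete, and palladium hydride formed during a slow coupling may move allyl double bonds into conjugation. The fallback sets out from 20 and comes back at 22. It separates C–Cl activation from allyl transfer:
- 20 is protected at both hydroxyls (MOMCl, i-Pr2NEt, CH2Cl2) to (2R,3S)-3-[5'-chloro-2',6-bis(methoxymethoxy)biphenyl-3-yl]-6-(4-chlorophenoxy)-7-(methoxymethoxy)-2-[(methoxymethoxy)methyl]-4-(prop-2-enyl)-2,3-dihydro-1-benzofuran F10.
- Miyaura borylation of both chlorides (B2pin2, Pd2(dba)3, XPhos, KOAc, dioxane, 100 °C) gives the bis(pinacolboronate) (2R,3S)-3-[2',6-bis(methoxymethoxy)-5'-(4,4,5,5-tetramethyl-1,3,2-dioxaborolan-2-yl)biphenyl-3-yl]-7-(methoxymethoxy)-2-[(methoxymethoxy)methyl]-4-(prop-2-enyl)-6-[4-(4,4,5,5-tetramethyl-1,3,2-dioxaborolan-2-yl)phenoxy]-2,3-dihydro-1-benzofuran F11.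
- Coupling of F11 with allyl bromide (Pd(PPh3)4, CsF, THF, 50 °C) gives (2R,3S)-3-[2',6-bis(methoxymethoxy)-5'-(prop-2-enyl)biphenyl-3-yl]-7-(methoxymethoxy)-2-[(methoxymethoxy)methyl]-4-(prop-2-enyl)-6-[4-(prop-2-enyl)phenoxy]-2,3-dihydro-1-benzofuran F12.
- The acid of step 14, applied for longer, removes all four MOM groups.

## Further compounds

F1 | step 8 | 3-bromo-2-[(4-methoxybenzyl)oxy]phenyl formate | COc1ccc(COc2c(Br)cccc2OC=O)cc1
F2 | step 8 | 3-bromo-2-[(4-methoxybenzyl)oxy]phenol | COc1ccc(COc2c(O)cccc2Br)cc1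
F3 | step 8 | 2-[(4-methoxybenzyl)oxy]benzene-1,3-diol | COc1ccc(COc2c(O)cccc2O)cc1
F4 | step 8 | 4-[(1S)-1-[5'-chloro-2',6-bis(methoxymethoxy)biphenyl-3-yl]prop-2-yn-1-yl]-2-[(4-methoxybenzyl)oxy]benzene-1,3-diol | C#C[C@H](c1ccc(O)c(OCc2ccc(OC)cc2)c1O)c1ccc(OCOC)c(-c2cc(Cl)ccc2OCOC)c1
F5 | step 8 | (3S)-3-[5'-chloro-2',6-bis(methoxymethoxy)biphenyl-3-yl]-7-[(4-methoxybenzyl)oxy]-2-methylidene-2,3-dihydro-1-benzofuran-6-ol | Oc1ccc2c(c1OCc1ccc(OC)cc1)OC(=C)[C@H]2c1ccc(OCOC)c(-c2cc(Cl)ccc2OCOC)c1
F6 | step 8 | 9-{[(2S,3S)-3-[5'-chloro-2',6-bis(methoxymethoxy)biphenyl-3-yl]-6-hydroxy-7-[(4-methoxybenzyl)oxy]-2,3-dihydro-1-benzofuran-2-yl]methyl}-9-borabicyclo[3.3.1]nonane | Oc1ccc2c(c1OCc1ccc(OC)cc1)O[C@@H](CB1C3CCCC1CCC3)[C@H]2c1ccc(OCOC)c(-c2cc(Cl)ccc2OCOC)c1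
F7 | step 8 | (2R,3S)-3-[5'-chloro-2',6-bis(methoxymethoxy)biphenyl-3-yl]-2-(hydroxymethyl)-7-[(4-methoxybenzyl)oxy]-2,3-dihydro-1-benzofuran-6-ol | Oc1ccc2c(c1OCc1ccc(OC)cc1)O[C@@H](CO)[C@H]2c1ccc(OCOC)c(-c2cc(Cl)ccc2OCOC)c1
F8 | step 9 | (2R,3S)-3-[5'-chloro-2',6-bis(methoxymethoxy)biphenyl-3-yl]-6-(4-chlorophenoxy)-7-[(4-methoxybenzyl)oxy]-3H-spiro[1-benzofuran-2,2'-oxirane] | Clc1ccc(Oc2ccc3c(c2OCc2ccc(OC)cc2)O[C@@]4(CO4)[C@H]3c2ccc(OCOC)c(-c3cc(Cl)ccc3OCOC)c2)cc1
F0 | step 10 | none | none
F9 | step 12 | (2R,3S)-4-bromo-3-[5'-chloro-2',6-bis(methoxymethoxy)biphenyl-3-yl]-6-(4-chlorophenoxy)-2-(hydroxymethyl)-2,3-dihydro-1-benzofuran-7-ol | Clc1ccc(Oc2cc(Br)c3c(c2O)O[C@@H](CO)[C@H]3c2ccc(OCOC)c(-c3cc(Cl)ccc3OCOC)c2)cc1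
F10 | step 13 | (2R,3S)-3-[5'-chloro-2',6-bis(methoxymethoxy)biphenyl-3-yl]-6-(4-chlorophenoxy)-7-(methoxymethoxy)-2-[(methoxymethoxy)methyl]-4-(prop-2-enyl)-2,3-dihydro-1-benzofuran | Clc1ccc(Oc2cc(CC=C)c3c(c2OCOC)O[C@@H](COCOC)[C@H]3c2ccc(OCOC)c(-c3cc(Cl)ccc3OCOC)c2)cc1
F11 | step 13 | (2R,3S)-3-[2',6-bis(methoxymethoxy)-5'-(4,4,5,5-tetramethyl-1,3,2-dioxaborolan-2-yl)biphenyl-3-yl]-7-(methoxymethoxy)-2-[(methoxymethoxy)methyl]-4-(prop-2-enyl)-6-[4-(4,4,5,5-tetramethyl-1,3,2-dioxaborolan-2-yl)phenoxy]-2,3-dihydro-1-benzofuran | CC1(C)OB(OC1(C)C)c1ccc(Oc2cc(CC=C)c3c(c2OCOC)O[C@@H](COCOC)[C@H]3c2ccc(OCOC)c(-c3cc(B4OC(C)(C)C(C)(C)O4)ccc3OCOC)c2)cc1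
F12 | step 13 | (2R,3S)-3-[2',6-bis(methoxymethoxy)-5'-(prop-2-enyl)biphenyl-3-yl]-7-(methoxymethoxy)-2-[(methoxymethoxy)methyl]-4-(prop-2-enyl)-6-[4-(prop-2-enyl)phenoxy]-2,3-dihydro-1-benzofuran | C=CCc1ccc(Oc2cc(CC=C)c3c(c2OCOC)O[C@@H](COCOC)[C@H]3c2ccc(OCOC)c(-c3cc(CC=C)ccc3OCOC)c2)cc1
A1 | alternative 1 | (4R)-3-[(2R,3S)-3-[2-bromo-4-[4-(prop-2-enyl)phenoxy]-3-(prop-2-enyloxy)phenyl]-2-hydroxy-3-[2',6-bis(methoxymethoxy)-5'-(prop-2-enyl)biphenyl-3-yl]propanoyl]-4-phenyl-1,3-oxazolidin-2-one | O=C1OC[C@@H](c2ccccc2)N1C(=O)[C@H](O)[C@H](c1ccc(Oc2ccc(CC=C)cc2)c(OCC=C)c1Br)c1ccc(OCOC)c(-c2cc(CC=C)ccc2OCOC)c1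
A2 | alternative 1 | (4R)-3-[(2E)-3-[2-bromo-4-[4-(prop-2-enyl)phenoxy]-3-(prop-2-enyloxy)phenyl]prop-2-enoyl]-4-phenyl-1,3-oxazolidin-2-one | O=C1OC[C@@H](c2ccccc2)N1C(=O)/C=C/c1ccc(Oc2ccc(CC=C)cc2)c(OCC=C)c1Br
A3 | alternative 1 | [2',6-bis(methoxymethoxy)-5'-(prop-2-enyl)biphenyl-3-yl]magnesium bromide | Br[Mg]c1ccc(OCOC)c(-c2cc(CC=C)ccc2OCOC)c1
A4 | alternative 2 | (4S)-4-[2',6-bis(methoxymethoxy)-5'-(prop-2-enyl)biphenyl-3-yl]-8-(methoxymethoxy)-5-(prop-2-enyl)-7-[4-(prop-2-enyl)phenoxy]chroman-2-ol (both anomers) | C=CCc1ccc(Oc2cc(CC=C)c3c(c2OCOC)OC(O)C[C@H]3c2ccc(OCOC)c(-c3cc(CC=C)ccc3OCOC)c2)cc1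
A5 | alternative 2 | 2-(methoxymethoxy)-5-(prop-2-enyl)-3-[4-(prop-2-enyl)phenoxy]phenol | C=CCc1ccc(Oc2cc(CC=C)cc(O)c2OCOC)cc1
A6 | alternative 2 | (2E)-3-[2',6-bis(methoxymethoxy)-5'-(prop-2-enyl)biphenyl-3-yl]prop-2-enal | O=C/C=C/c1ccc(OCOC)c(-c2cc(CC=C)ccc2OCOC)c1
A7 | alternative 3 | {[(2R,3S)-3-[2',6-bis(methoxymethoxy)-5'-(prop-2-enyl)biphenyl-3-yl]-6-[4-(prop-2-enyl)phenoxy]-7-(prop-2-enyloxy)-2,3-dihydro-1-benzofuran-2-yl]methoxy}tri(propan-2-yl)silane | C=CCc1ccc(Oc2ccc3c(c2OCC=C)O[C@@H](CO[Si](C(C)C)(C(C)C)C(C)C)[C@H]3c2ccc(OCOC)c(-c3cc(CC=C)ccc3OCOC)c2)cc1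
A8 | alternative 3 | {2-[2-(diazo{2',6-bis(methoxymethoxy)-5'-(prop-2-enyl)biphenyl-3-yl}methyl)-5-[4-(prop-2-enyl)phenoxy]-6-(prop-2-enyloxy)phenoxy]ethoxy}tri(propan-2-yl)silane | [N-]=[N+]=C(c1ccc(Oc2ccc(CC=C)cc2)c(OCC=C)c1OCCO[Si](C(C)C)(C(C)C)C(C)C)c1ccc(OCOC)c(-c2cc(CC=C)ccc2OCOC)c1
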